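**Strategy**

The indole is disconnected across N1–C7a and C3–C3a, so that the benzo ring is delivered as 3,5-dibromobenzyne and the pyrrole carbons as a three-atom N–C–C unit. In one operation the aryne annulation forges both bonds and closes the five-membered lactam ring, giving a 4,6-dibromo-3-(methylthio)oxindole. It exploits the fact that N1 and C3 are attached to neighbouring benzo-ring carbons (C7a, C3a) and that the C4 bromine flanks C3a, which steers nitrogen to C7a. The precursors are a 2,4-dibromo-6-silylaryl triflate and an N-methoxy amide carrying chlorine and SMe on its alpha carbon; thionation and S-methylation then aromatise the ring.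

Key step: step 5

Remark: the alpha-chloro amide, both oxindoles and the thiolactam each carry one stereocentre and are made and used as racemates, since the target is achiral; the thiolactam is drawn as its thione tautomer.

**Route**

Step 1
Reactants: 1 2,4,6-tribromophenol; 2 hexamethyldisilazane
Product: 3 (2,4,6-tribromophenoxy)trimethylsilane
Conditions: HMDS (0.6 equiv), THF, reflux; volatiles removed in vacuo, crude used
Reagents that add atoms: hexamethyldisilazane (2), C[Si](C)(C)N[Si](C)(C)C
Why: O-silylation of the acidic phenol by transsilylation with hexamethyldisilazane is driven by loss of ammonia and should give a silyl ether clean enough to use directly.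

Step 2
Reactants: 3 (2,4,6-tribromophenoxy)trimethylsilane; 4 trifluoromethanesulfonic anhydride
Product: 7 2,4-dibromo-6-(trimethylsilyl)phenyl trifluoromethanesulfonate, via ortho-lithiated silyl ether 5 (not isolated), via lithium 2,4-dibromo-6-(trimethylsilyl)phenoxide 6 (not isolated)
Conditions: n-BuLi (1.05 equiv), THF, −100 to −78 °C; then Tf2O (1.2 equiv), −78 °C to rt
Reagents that add atoms: trifluoromethanesulfonic anhydride (4), O=S(=O)(OS(=O)(=O)C(F)(F)F)C(F)(F)F
Why: Bromine–lithium exchange is favoured at a bromine ortho to the silyloxy group (inductive activation, O–Li coordination), and only that aryllithium can undergo the 1,3-O-to-C silyl shift (retro-Brook rearrangement), so phenoxide 6 should form irreversibly and be O-sulfonylated by Tf2O, the standard route to ortho-silylaryl triflates.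

Step 3
Reactants: 8 (methylthio)acetic acid; 9 O-methylhydroxylamine hydrochloride
Product: 11 N-methoxy-2-(methylthio)acetamide, via acyl imidazole 10 (not isolated)
Conditions: CDI (1.1 equiv), CH2Cl2, rt; then MeONH2·HCl (1.2 equiv), rt
Reagents that add atoms: none
Why: Amide coupling through the acyl imidazole: carbonyldiimidazole activates the acid with loss of CO2, and the imidazole released frees O-methylhydroxylamine from its salt, which is acylated on nitrogen.

Step 4
Reactants: 11 N-methoxy-2-(methylthio)acetamide; 12 N-chlorosuccinimide
Product: 13 racemic 2-chloro-N-methoxy-2-(methylthio)acetamide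
Conditions: NCS (1.0 equiv), CH2Cl2, 0 °C to rt; succinimide filtered off, crude used at once
Reagents that add atoms: N-chlorosuccinimide (12), O=C1CCC(=O)N1Cl
Why: Pummerer-type alpha-chlorination of a sulfide: S-chlorination gives a chlorosulfonium ion, loss of HCl at the more acidic methylene next to the carbonyl gives a thionium ion, and chloride adds to it without facial bias, so the new centre is racemic.

Step 5
Reactants: 7 2,4-dibromo-6-(trimethylsilyl)phenyl trifluoromethanesulfonate; 13 racemic 2-chloro-N-methoxy-2-(methylthio)acetamide
Product: 16 racemic 4,6-dibromo-1-methoxy-3-(methylthio)indolin-2-one, via 3,5-dibromobenzyne 14 (not isolated), via N-arylated arylcesium 15 (not isolated)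
Conditions: CsF (3 equiv), MeCN, 0 °C to rt; 13 in 1.5-fold excess, anhydrous
Reagents that add atoms: none
Why: Proposed new method: fluoride attacks silicon of 7 and triflate departs to give aryne 14, while CsF also removes the N–H proton of 13; the hydroxamate nitrogen adds to the aryne carbon remote from the flanking bromine to give aryl anion 15, whose carbanion at the future C3a displaces chloride from the neighbouring sulfur-activated carbon (or captures the azaoxyallyl/thionium carbon if chloride has already left), so that N1–C7a and C3–C3a form in one operation. The closest known reaction types are aryne N-arylation of amide anions with intramolecular capture of the aryl anion, aryne insertion into amide N–C bonds and (3+2) annulations of azaoxyallyl cations generated from alpha-halo hydroxamates. The one new ring, the five-membered lactam, closes in a 5-exo-tet mode. The new stereocentre at C3 has no controlling element and should form as a racemate, which is acceptable because C3 becomes sp2 in step 8. The step needs nitrogen to add meta and carbon ortho to the neighbouring bromine, which the inductive distortion of the aryne by the adjacent C–Br bond secures, and N- over O-arylation, which the more nucleophilic hydroxamate nitrogen secures; the excess of 13 should keep the acidic product from being arylated at C3.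

Step 6
Reactants: 16 racemic 4,6-dibromo-1-methoxy-3-(methylthio)indolin-2-one
Product: 17 racemic 4,6-dibromo-3-(methylthio)indolin-2-one
Conditions: Mo(CO)6 (1.2 equiv), MeCN/H2O (15:1), 85 °C
Reagents that add atoms: none
Why: Reductive N–O cleavage of an N-alkoxy lactam by zerovalent molybdenum, which inserts into the weak N–O bond and is hydrolysed by water, should leave the aryl bromides and the thioether untouched.

Step 7
Reactants: 17 racemic 4,6-dibromo-3-(methylthio)indolin-2-one; 18 Lawesson's reagent
Product: 19 racemic 4,6-dibromo-3-(methylthio)indoline-2-thione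
Conditions: Lawesson's reagent (0.6 equiv), toluene, 80 °C, argon; crude used directly
Reagents that add atoms: Lawesson's reagent (18), COc1ccc(cc1)P1(=S)SP(=S)(S1)c1ccc(OC)cc1
Why: Thionation of the secondary lactam, the only carbonyl group present, proceeds by Wittig-like O/S exchange through a four-membered thiaoxaphosphetane.

Step 8
Reactants: 19 racemic 4,6-dibromo-3-(methylthio)indoline-2-thione; 20 iodomethane
Product: 21 4,6-dibromo-2,3-bis(methylthio)-1H-indole
Conditions: MeI (1.05 equiv), K2CO3 (1.5 equiv), acetone, 0 °C to rt
Reagents that add atoms: iodomethane (20), CI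
Why: Base removes the acidic C3–H of the thiolactam to give the aromatic indole-2-thiolate, which is alkylated at soft sulfur by MeI (S-alkylation of a thioamide anion), so the pyrrole ring aromatises and the C3 stereocentre vanishes.

**Compound list**

1 | 2,4,6-tribromophenol | Oc1c(Br)cc(Br)cc1Br | starting material
2 | hexamethyldisilazane | C[Si](C)(C)N[Si](C)(C)C | starting material
3 | (2,4,6-tribromophenoxy)trimethylsilane | C[Si](C)(C)Oc1c(Br)cc(Br)cc1Br | intermediate
4 | trifluoromethanesulfonic anhydride | O=S(=O)(OS(=O)(=O)C(F)(F)F)C(F)(F)F | starting material
5 | ortho-lithiated silyl ether, [3,5-dibromo-2-(trimethylsilyloxy)phenyl]lithium | [Li]c1cc(Br)cc(Br)c1O[Si](C)(C)C | intermediate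
6 | lithium 2,4-dibromo-6-(trimethylsilyl)phenoxide | [Li+].[O-]c1c(Br)cc(Br)cc1[Si](C)(C)C | intermediate
7 | 2,4-dibromo-6-(trimethylsilyl)phenyl trifluoromethanesulfonate | C[Si](C)(C)c1cc(Br)cc(Br)c1OS(=O)(=O)C(F)(F)F | intermediate
8 | (methylthio)acetic acid | CSCC(=O)O | starting material
9 | O-methylhydroxylamine hydrochloride | CON.Cl | starting material
10 | acyl imidazole, 1-(imidazol-1-yl)-2-(methylthio)ethan-1-one | CSCC(=O)n1ccnc1 | intermediate
11 | N-methoxy-2-(methylthio)acetamide | CSCC(=O)NOC | intermediate
12 | N-chlorosuccinimide | O=C1CCC(=O)N1Cl | starting material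
13 | racemic 2-chloro-N-methoxy-2-(methylthio)acetamide | CSC(Cl)C(=O)NOC | intermediate
14 | 3,5-dibromobenzyne (3,5-dibromo-1,2-didehydrobenzene) | BrC1=CC(Br)=CC#C1 | intermediate
15 | N-arylated arylcesium, racemic [4,6-dibromo-2-(2-chloro-N-methoxy-2-(methylthio)acetamido)phenyl]cesium | CSC(Cl)C(=O)N(OC)c1cc(Br)cc(Br)[c-]1.[Cs+] | intermediate
16 | racemic 4,6-dibromo-1-methoxy-3-(methylthio)indolin-2-one | CSC1C(=O)N(OC)c2cc(Br)cc(Br)c21 | intermediate
17 | racemic 4,6-dibromo-3-(methylthio)indolin-2-one | CSC1C(=O)Nc2cc(Br)cc(Br)c21 | intermediate
18 | Lawesson's reagent, 2,4-bis(4-methoxyphenyl)-1,3,2,4-dithiadiphosphetane 2,4-disulfide | COc1ccc(cc1)P1(=S)SP(=S)(S1)c1ccc(OC)cc1 | starting material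
19 | racemic 4,6-dibromo-3-(methylthio)indoline-2-thione | CSC1C(=S)Nc2cc(Br)cc(Br)c21 | intermediate
20 | iodomethane | CI | starting material
21 | 4,6-dibromo-2,3-bis(methylthio)-1H-indole | CSc1[nH]c2cc(Br)cc(Br)c2c1SC | target

**Step count**

Total: 8 steps. Longest linear sequence: 6 steps (steps 1, 2, 5, 6, 7, 8; the amide branch through steps 3 and 4 is equally long).

**Steps most likely to fail**

1. Step 5 (proposed new method).
   - What may go wrong: the deprotonated alpha-chloro hydroxamate may ionise and oligomerise before it meets the short-lived aryne. The aryl anion may be protonated, or may expel the neighbouring bromide to form a second aryne, before ring closure. Oxygen may add to the aryne in place of nitrogen. The acidic C3–H of the product may be arylated by further aryne.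
   - Fallback (known chemistry, Gassman oxindole synthesis): it sets out from (methylthio)acetic acid 8 and comes back at oxindole 17, so steps 5 and 6 are bypassed. Acid 8 is esterified (EtOH, catalytic H2SO4, reflux) to ethyl (methylthio)acetate F1. Commercial 3,5-dibromoaniline (Nc1cc(Br)cc(Br)c1) is N-chlorinated with tert-butyl hypochlorite in CH2Cl2 at −65 °C to N-chloro-3,5-dibromoaniline F2. Addition of F1 gives [(3,5-dibromophenyl)amino](2-ethoxy-2-oxoethyl)methylsulfonium chloride F3. Et3N generates the sulfur ylide, whose [2,3]-sigmatropic (Sommelet–Hauser-type) rearrangement onto either of the two equivalent ortho carbons, followed by rearomatisation, should give ethyl 2-(2-amino-4,6-dibromophenyl)-2-(methylthio)acetate F4. Dilute HCl closes the lactam to 17. The symmetry of the aniline leaves no regiochemical question.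

2. Step 2.
   - What may go wrong: exchange at the para bromine or halogen scrambling before the silyl shift, and incomplete O-triflation of the hindered, electron-poor phenoxide in the same flask.
   - Fallback: it sets out from 2,4,6-tribromophenol 1 and comes back at triflate 7. It replaces the silyl migration by chelation-directed exchange with external C-silylation and moves the triflation to an isolated phenol. Phenol 1 is protected with chloromethyl methyl ether and iPr2NEt in CH2Cl2 as 1,3,5-tribromo-2-(methoxymethoxy)benzene F5. n-BuLi in Et2O at −78 °C, with lithium held by the acetal oxygens, should give [3,5-dibromo-2-(methoxymethoxy)phenyl]lithium F6. Quenching with Me3SiCl gives [3,5-dibromo-2-(methoxymethoxy)phenyl]trimethylsilane F7. HCl in MeOH at rt removes the acetal to give 2,4-dibromo-6-(trimethylsilyl)phenol F8. Tf2O 4 and pyridine in CH2Cl2 at 0 °C convert F8 into 7.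

3. Step 4.
   - What may go wrong: N-chlorination of the hydroxamate N–H by the electrophilic chlorine source, over-chlorination at carbon, and hydrolysis or self-alkylation of the labile alpha-chloro sulfide during handling.
   - Fallback: it sets out from amide 11 and comes back at chloride 13. Amide 11 is oxidised with NaIO4 in MeOH/H2O at 0 °C to N-methoxy-2-(methylsulfinyl)acetamide F9 (racemic at sulfur). A chloride-terminated Pummerer reaction of this sulfoxide with Me3SiCl in CH2Cl2 at rt should deliver 13 with no electrophilic chlorine present.

**Further compounds**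

F1 | step 5 | ethyl (methylthio)acetate | CCOC(=O)CSC
F2 | step 5 | N-chloro-3,5-dibromoaniline | ClNc1cc(Br)cc(Br)c1
F3 | step 5 | [(3,5-dibromophenyl)amino](2-ethoxy-2-oxoethyl)methylsulfonium chloride | CCOC(=O)C[S+](C)Nc1cc(Br)cc(Br)c1.[Cl-]
F4 | step 5 | racemic ethyl 2-(2-amino-4,6-dibromophenyl)-2-(methylthio)acetate | CCOC(=O)C(SC)c1c(N)cc(Br)cc1Br
F5 | step 2 | 1,3,5-tribromo-2-(methoxymethoxy)benzene | COCOc1c(Br)cc(Br)cc1Br
F6 | step 2 | [3,5-dibromo-2-(methoxymethoxy)phenyl]lithium | [Li]c1cc(Br)cc(Br)c1OCOC
F7 | step 2 | [3,5-dibromo-2-(methoxymethoxy)phenyl]trimethylsilane | COCOc1c(Br)cc(Br)cc1[Si](C)(C)C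
F8 | step 2 | 2,4-dibromo-6-(trimethylsilyl)phenol | Oc1c(Br)cc(Br)cc1[Si](C)(C)C
F9 | step 4 | N-methoxy-2-(methylsulfinyl)acetamide | CS(=O)CC(=O)NOC
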